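**Retrosynthetic overview**
1. Target ⇐ global desilylation/protodesilylation of a (Z)-alkenylsilane ⇐ trans-hydrosilylation of a 22-membered cycloalkyne, which fixes the E-alkene.
2. Cycloalkyne ⇐ ring-closing alkyne metathesis (RCAM) of an acyclic diaryl ether bearing two methyl-capped alkyne chains.
3. (R)-Carbinol ⇐ ketoreductase reduction of the acyclic aryl ketone (the only stereocentre), done on the free triphenol after acid-labile groups are removed.
4. Chains ⇐ Grignard addition/oxidation at the ring-B aldehyde and Negishi sp3–sp2 coupling at the ring-A bromide.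
5. Diaryl ether ⇐ Chan–Lam–Evans coupling of syringaldehyde with 3-bromo-5-methoxyphenylboronic acid. Ring order: both benzene rings are purchased; the macrocycle is the only ring formed (step 12).

Assumption: the SMILES encodes the (R)-carbinol and the (E)-alkene; 1-propynyllithium, the Mo alkylidyne catalyst and a ketoreductase screening panel are taken as commercial.

**Route**

Step 1
Reactants: 1 syringaldehyde (4-hydroxy-3,5-dimethoxybenzaldehyde); 2 (3-bromo-5-methoxyphenyl)boronic acid
Product: 3, 4-(3-bromo-5-methoxyphenoxy)-3,5-dimethoxybenzaldehyde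
Conditions: 2 (2.5 equiv), Cu(OAc)2 (1.5 equiv), pyridine, 4 Å MS, CH2Cl2, air, rt
Reagents that add atoms: none (both partners are numbered reactants)
Why: Chan–Lam–Evans O-arylation works at room temperature on hindered, electron-poor 2,6-disubstituted phenols and leaves the aldehyde and aryl bromide untouched.

Step 2
Reactants: 3
Product: 4, 4-(3-bromo-5-hydroxyphenoxy)-3,5-dihydroxybenzaldehyde
Conditions: BBr3 (6 equiv), CH2Cl2, −78 °C → rt; then MeOH/H2O
Reagents that add atoms: none
Why: BBr3 ether cleavage removes all three aryl methyl ethers while the diaryl ether, ArBr and (after aqueous work-up) the aldehyde survive; it is done now because no acid-sensitive group is present yet.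

Step 3
Reactants: 4
Product: 5, 4-[3-bromo-5-(methoxymethoxy)phenoxy]-3,5-bis(methoxymethoxy)benzaldehyde
Conditions: MOMCl (4.5 equiv), i-Pr2NEt, CH2Cl2, 0 °C → rt
Reagents that add atoms: chloromethyl methyl ether (MOMCl), COCCl
Why: Phenol O-alkylation gives MOM acetals that do not migrate and tolerate the Grignard, oxidation and organozinc steps that follow.

Step 4
Reactants: 6 1,6-dibromohexane (3 equiv); 7 1-propynyllithium
Product: 8, 9-bromonon-2-yne
Conditions: THF/DMPU, 0 °C → rt; distil
Reagents that add atoms: none (both numbered reactants)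
Why: SN2 acetylide alkylation of a primary bromide; excess dibromide suppresses double alkylation.

Step 5
Reactants: 5; 8 (as its Grignard reagent)
Product: 9, rac-1-{4-[3-bromo-5-(methoxymethoxy)phenoxy]-3,5-bis(methoxymethoxy)phenyl}dec-8-yn-1-ol
Conditions: 8, Mg, THF; then 5, −78 → 0 °C
Reagents that add atoms: none
Why: Grignard 1,2-addition to the unhindered aryl aldehyde; the aryl bromide, MOM ethers and internal alkyne are inert at this temperature.

Step 6
Reactants: 9
Product: 10, 1-{4-[3-bromo-5-(methoxymethoxy)phenoxy]-3,5-bis(methoxymethoxy)phenyl}dec-8-yn-1-one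
Conditions: Dess–Martin periodinane, NaHCO3, CH2Cl2, rt
Reagents that add atoms: none
Why: Dess–Martin oxidation of a benzylic secondary alcohol is mild, buffered and compatible with the MOM acetals.

Step 7
Reactants: 11 1,5-dibromopentane (3 equiv); 7 1-propynyllithium
Product: 12, 8-bromooct-2-yne
Conditions: THF/DMPU, 0 °C → rt; distil
Reagents that add atoms: none
Why: Same SN2 acetylide alkylation as step 4.

Step 8
Reactants: 10; 12 (as its alkylzinc bromide)
Product: 13, 1-{3,5-bis(methoxymethoxy)-4-[3-(methoxymethoxy)-5-(oct-6-yn-1-yl)phenoxy]phenyl}dec-8-yn-1-one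
Conditions: 12, Zn dust, LiCl, THF, 50 °C; then 10, Pd(OAc)2/SPhos (2/4 mol %), THF, rt → 50 °C
Reagents that add atoms: none
Why: Negishi sp3–sp2 coupling of a primary alkylzinc halide, which does not add to the aryl ketone or touch the internal alkynes, so no ketone protection is needed.

Step 9
Reactants: 13
Product: 14, 1-{3,5-dihydroxy-4-[3-hydroxy-5-(oct-6-yn-1-yl)phenoxy]phenyl}dec-8-yn-1-one
Conditions: 3 M aq HCl, MeOH/THF, 50 °C
Reagents that add atoms: none
Why: Acidic acetal hydrolysis removes the MOM groups at the acid-stable ketone stage, before any stereocentre exists, and gives a polar substrate suited to the enzyme.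

Step 10
Reactants: 14
Product: 15, 5-[(1R)-1-hydroxydec-8-yn-1-yl]-2-[3-hydroxy-5-(oct-6-yn-1-yl)phenoxy]benzene-1,3-diol
Conditions: (R)-selective ketoreductase (NADPH-dependent alcohol dehydrogenase from a screening panel), NADP+ (cat.), i-PrOH (or glucose/GDH), phosphate buffer pH 7, 10–20% DMSO, 30 °C
Reagents that add atoms: none (hydride only)
Why: Biocatalytic asymmetric carbonyl reduction; the enzyme delivers hydride from NADPH to the si face of the aryl ketone (anti-Prelog sense), giving the (R)-carbinol, the only stereocentre.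

Step 11
Reactants: 15
Product: 16, (R)-tetrakis-TBS ether: tert-butyl{[(1R)-1-{3,5-bis(TBSO)-4-[3-(TBSO)-5-(oct-6-yn-1-yl)phenoxy]phenyl}dec-8-yn-1-yl]oxy}dimethylsilane
Conditions: TBSOTf (6 equiv), 2,6-lutidine, CH2Cl2, 0 °C → rt
Reagents that add atoms: tert-butyldimethylsilyl triflate, CC(C)(C)[Si](C)(C)OS(=O)(=O)C(F)(F)F
Why: Exhaustive O-silylation under basic conditions masks all protic groups for the Mo catalyst without risk to the benzylic stereocentre.

Step 12
Reactants: 16
Product: 17, 22-membered cycloalkyne, (R)-tetrakis-TBS ether (ArB–CH(OTBS)–(CH2)6–C≡C–(CH2)5–ArA; but-2-yne lost)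
Conditions: [Mo(≡CC6H4-4-OMe)(OSiPh3)3] (5–10 mol %), toluene (2 mM), 5 Å MS, 80 °C
Reagents that add atoms: none
Why: Ring-closing alkyne metathesis of two methyl-capped alkynes is driven by trapping but-2-yne on 5 Å sieves and tolerates silyl ethers and the diaryl ether; it avoids the E/Z mixture of olefin RCM.

Step 13
Reactants: 17
Product: 18, macrocyclic (Z)-alkenyl triethoxysilane, tetrakis-TBS ether (about 1:1 mixture of the two regioisomers with Si on either former alkyne carbon; both converge in step 14)
Conditions: (EtO)3SiH (1.3 equiv), [Cp*Ru(MeCN)3]PF6 (5–10 mol %), CH2Cl2, 0 °C → rt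
Reagents that add atoms: triethoxysilane, CCO[SiH](OCC)OCC
Why: Ru-catalysed trans-hydrosilylation adds H and Si anti across the alkyne, so the two carbon chains end up trans.

Step 14
Reactants: 18
Product: 19, target
Conditions: TBAF (excess), CuI (cat.), THF, rt → 40 °C, Ar; aq NH4Cl work-up
Reagents that add atoms: none
Why: Fluoride-mediated protodesilylation replaces C–Si with C–H with retention to give the (E)-alkene, and the same fluoride cleaves the three aryl and one benzylic TBS ethers under non-acidic conditions that cannot ionise the benzylic carbinol.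

**Compound list**
1 | syringaldehyde | COc1cc(C=O)cc(OC)c1O | starting material
2 | (3-bromo-5-methoxyphenyl)boronic acid | COc1cc(Br)cc(c1)B(O)O | starting material
3 | 4-(3-bromo-5-methoxyphenoxy)-3,5-dimethoxybenzaldehyde | COc1cc(Br)cc(c1)Oc1c(OC)cc(C=O)cc1OC | intermediate
4 | 4-(3-bromo-5-hydroxyphenoxy)-3,5-dihydroxybenzaldehyde | Oc1cc(Br)cc(c1)Oc1c(O)cc(C=O)cc1O | intermediate
5 | tris-MOM aldehyde | COCOc1cc(Br)cc(c1)Oc1c(OCOC)cc(C=O)cc1OCOC | intermediate
6 | 1,6-dibromohexane | BrCCCCCCBr | starting material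
7 | 1-propynyllithium | [Li]C#CC | starting material
8 | 9-bromonon-2-yne | CC#CCCCCCCBr | intermediate
9 | racemic bromo-aryl decynol (tris-MOM) | CC#CCCCCCCC(O)c1cc(OCOC)c(Oc2cc(Br)cc(OCOC)c2)c(OCOC)c1 | intermediate
10 | bromo-aryl decynone (tris-MOM) | CC#CCCCCCCC(=O)c1cc(OCOC)c(Oc2cc(Br)cc(OCOC)c2)c(OCOC)c1 | intermediate
11 | 1,5-dibromopentane | BrCCCCCBr | starting material
12 | 8-bromooct-2-yne | CC#CCCCCCBr | intermediate
13 | diyne ketone (tris-MOM) | CC#CCCCCCCC(=O)c1cc(OCOC)c(Oc2cc(CCCCCC#CC)cc(OCOC)c2)c(OCOC)c1 | intermediate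
14 | diyne ketone triphenol | CC#CCCCCCCC(=O)c1cc(O)c(Oc2cc(CCCCCC#CC)cc(O)c2)c(O)c1 | intermediate
15 | (R)-diyne carbinol triphenol | CC#CCCCCCC[C@@H](O)c1cc(O)c(Oc2cc(CCCCCC#CC)cc(O)c2)c(O)c1 | intermediate
16 | (R)-tetrakis-TBS diyne | CC#CCCCCCC[C@@H](O[Si](C)(C)C(C)(C)C)c1cc(O[Si](C)(C)C(C)(C)C)c(Oc2cc(CCCCCC#CC)cc(O[Si](C)(C)C(C)(C)C)c2)c(O[Si](C)(C)C(C)(C)C)c1 | intermediate
17 | (R)-macrocyclic alkyne, tetrakis-TBS | CC(C)(C)[Si](C)(C)Oc1cc2cc(c1)Oc1c(O[Si](C)(C)C(C)(C)C)cc(cc1O[Si](C)(C)C(C)(C)C)[C@H](O[Si](C)(C)C(C)(C)C)CCCCCCC#CCCCCC2 | intermediate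
18 | (R)-macrocyclic (Z)-alkenyl triethoxysilane, tetrakis-TBS (one regioisomer shown) | CC(C)(C)[Si](C)(C)Oc1cc2cc(c1)Oc1c(O[Si](C)(C)C(C)(C)C)cc(cc1O[Si](C)(C)C(C)(C)C)[C@H](O[Si](C)(C)C(C)(C)C)CCCCCC/C(=C/CCCCC2)[Si](OCC)(OCC)OCC | intermediate
19 | target | Oc1cc2cc(c1)Oc1c(O)cc(cc1O)[C@H](O)CCCCCC/C=C/CCCCC2 | target

**Totals**
Total steps: 14. Longest linear sequence: 12 (steps 1, 2, 3, 5, 6, 8, 9, 10, 11, 12, 13, 14 from syringaldehyde).

**Steps most likely to fail, with fallbacks**
- Step 1 (Chan–Lam–Evans coupling of a hindered, electron-poor phenol). Fallback: metal-free O-arylation of syringaldehyde with (3-bromo-5-methoxyphenyl)(2,4,6-trimethoxyphenyl)iodonium tosylate, made from 1-bromo-3-iodo-5-methoxybenzene, mCPBA, TsOH and 1,3,5-trimethoxybenzene, to give the same 3.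
- Step 10 (ketoreductase on a bulky aryl long-chain ketone; activity or ee may be inadequate across the panel). Fallback: silylate the three phenols of 14, then reduce chemocatalytically with (S)-Me-CBS/BH3·SMe2 or Ru–(R,R)-TsDPEN transfer hydrogenation, and silylate the carbinol to rejoin the route at 16.
- Step 12 (RCAM; catalyst sensitivity or oligomerisation). Fallback: build the bis-terminal-alkene analogue (8-bromooct-1-ene in step 5, 7-bromohept-1-ene in step 8) and close by olefin RCM with Grubbs II under thermodynamic control, removing residual Z isomer on AgNO3-silica before fluoride deprotection.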